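**Retrosynthetic overview**
- Last operations are desilylation and saponification. No ring is formed anywhere: the benzene ring is bought with the iodophenol starting material.
- The two side chains differ, so the arene–CH2 bond of the hydroxygeranyl arm is cut. This gives fragment A (an aryl iodide already carrying the protected hydroxyprenyl arm) and fragment B (an S-configured allylic chloride), joined by a Negishi allyl–aryl coupling.
- Fragment A: O-allylation and aromatic Claisen rearrangement, oxidative cleavage to the arylacetaldehyde, E-selective Wittig with a formyl ylide, then Luche reduction.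
- Fragment B: E-selective Wittig, crossed Claisen to a β-keto ester, ketoreductase reduction to set the only stereocentre, then Wittig to build the prenyl terminus.

Assumption: an S-selective ketoreductase for the β-keto ester is found by screening a commercial enzyme panel, and the configuration of the product is confirmed by Mosher ester analysis.

Abbreviations: TBS = tert-butyldimethylsilyl, TBDPS = tert-butyldiphenylsilyl, PPTS = pyridinium p-toluenesulfonate.

**Route**

Step 1
Reactants: 1 methyl 4-hydroxy-3-iodobenzoate; 2 allyl bromide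
Product: 3 methyl 3-iodo-4-(prop-2-en-1-yloxy)benzoate
Conditions: K2CO3, acetone, reflux
Reagents that add atoms: none
Why: Williamson ether synthesis, in which the acidic phenol (para ester, ortho iodine) is alkylated cleanly on oxygen by the allylic bromide.

Step 2
Reactants: 3 methyl 3-iodo-4-(prop-2-en-1-yloxy)benzoate
Product: 5 methyl 4-hydroxy-3-iodo-5-(prop-2-en-1-yl)benzoate, via ortho-dienone 4 (not isolated)
Conditions: PhNEt2, 195 °C, argon
Reagents that add atoms: none
Why: Aromatic Claisen rearrangement, which can only end productively at the one free ortho carbon (the other carries iodine, the para position the ester), after which dienone 4 tautomerises to the phenol.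

Step 3
Reactants: 5 methyl 4-hydroxy-3-iodo-5-(prop-2-en-1-yl)benzoate
Product: 6 methyl 3-iodo-4-methoxy-5-(prop-2-en-1-yl)benzoate
Conditions: MeI, K2CO3, DMF, rt
Reagents that add atoms: iodomethane, CI
Why: Williamson O-methylation of the hindered phenoxide in a dipolar solvent, done now so that no free phenol can attack the side chain once it is oxidised.

Step 4
Reactants: 6 methyl 3-iodo-4-methoxy-5-(prop-2-en-1-yl)benzoate
Product: 8 methyl 3-iodo-4-methoxy-5-(2-oxoethyl)benzoate, via vicinal diol 7 (not isolated)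
Conditions: OsO4 (2 mol %), NaIO4, 2,6-lutidine, dioxane/H2O 3:1, rt; used crude
Reagents that add atoms: osmium tetroxide, O=[Os](=O)(=O)=O; sodium periodate, [Na+].[O-]I(=O)(=O)=O (regenerates OsO4 and is the final oxygen source)
Why: Lemieux–Johnson oxidation, in which dihydroxylation of the only alkene and periodate glycol cleavage give the arylacetaldehyde while the aryl iodide and ester are inert.

Step 5
Reactants: 8 methyl 3-iodo-4-methoxy-5-(2-oxoethyl)benzoate; 9 2-(triphenylphosphoranylidene)propanal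
Product: 10 methyl 3-iodo-4-methoxy-5-[(2E)-3-methyl-4-oxobut-2-en-1-yl]benzoate
Conditions: toluene, 80 °C
Reagents that add atoms: none
Why: Wittig olefination with a formyl-stabilised ylide, which gives the E-trisubstituted enal under thermodynamic control and does not react on with the hindered conjugated product aldehyde.

Step 6
Reactants: 10 methyl 3-iodo-4-methoxy-5-[(2E)-3-methyl-4-oxobut-2-en-1-yl]benzoate
Product: 11 methyl 3-[(2E)-4-hydroxy-3-methylbut-2-en-1-yl]-5-iodo-4-methoxybenzoate
Conditions: NaBH4, CeCl3·7H2O, MeOH, 0 °C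
Reagents that add atoms: none
Why: Luche reduction gives clean 1,2-reduction of the enal and leaves the methyl benzoate, the aryl iodide and the alkene geometry untouched.

Step 7
Reactants: 11 methyl 3-[(2E)-4-hydroxy-3-methylbut-2-en-1-yl]-5-iodo-4-methoxybenzoate
Product: 12 methyl 3-[(2E)-4-(TBS-oxy)-3-methylbut-2-en-1-yl]-5-iodo-4-methoxybenzoate (fragment A)
Conditions: TBSCl, imidazole, DMF, rt
Reagents that add atoms: tert-butyldimethylsilyl chloride, CC(C)(C)[Si](C)(C)Cl
Why: Silyl ether protection of the primary allylic alcohol removes the only acidic proton before the organometallic coupling.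

Step 8
Reactants: 13 (TBS-oxy)acetaldehyde; 14 ethyl 2-(triphenylphosphoranylidene)propanoate
Product: 15 ethyl (2E)-4-(TBS-oxy)-2-methylbut-2-enoate
Conditions: CH2Cl2, rt
Reagents that add atoms: none
Why: Wittig olefination with an ester-stabilised α-methyl ylide reliably gives the E-trisubstituted enoate (typically at least 95:5).

Step 9
Reactants: 15 ethyl (2E)-4-(TBS-oxy)-2-methylbut-2-enoate; 16 tert-butyl acetate
Product: 18 tert-butyl (4E)-6-(TBS-oxy)-4-methyl-3-oxohex-4-enoate, via lithium ester enolate 17 (not isolated)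
Conditions: LiN(SiMe3)2 (3 equiv), 16 (3 equiv), THF, −78 °C; then 15, −78 to −20 °C; AcOH quench
Reagents that add atoms: lithium bis(trimethylsilyl)amide, [Li]N([Si](C)(C)C)[Si](C)(C)C (its lithium stays only in 17)
Why: Crossed Claisen condensation, in which the non-self-condensing tert-butyl acetate enolate acylates at the ethyl ester and the β-keto ester is held as its enolate until quench, which prevents over-addition.

Step 10
Reactants: 18 tert-butyl (4E)-6-(TBS-oxy)-4-methyl-3-oxohex-4-enoate
Product: 19 tert-butyl (3S,4E)-6-(TBS-oxy)-3-hydroxy-4-methylhex-4-enoate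
Conditions: ketoreductase (S-selective, NADPH-dependent alcohol dehydrogenase class), NADP+ (cat.), i-PrOH (15 vol %), KH2PO4/K2HPO4 buffer pH 7.0, 30 °C
Reagents that add atoms: none
Why: Enzymatic asymmetric ketone reduction, in which the ketoreductase delivers hydride from NADPH to one enantiotopic face of the β-keto ester and so sets C3 as S, with isopropanol recycling the cofactor and the alkene, ester and silyl ether untouched at neutral pH.

Step 11
Reactants: 19 tert-butyl (3S,4E)-6-(TBS-oxy)-3-hydroxy-4-methylhex-4-enoate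
Product: 20 tert-butyl (3S,4E)-6-(TBS-oxy)-3-(TBDPS-oxy)-4-methylhex-4-enoate
Conditions: TBDPSCl, imidazole, DMAP (cat.), DMF, rt to 40 °C
Reagents that add atoms: tert-butyldiphenylsilyl chloride, CC(C)(C)[Si](Cl)(c1ccccc1)c1ccccc1
Why: Silylation with the bulkier, more acid-stable TBDPS group makes the later selective removal of the primary TBS ether dependable.

Step 12
Reactants: 20 tert-butyl (3S,4E)-6-(TBS-oxy)-3-(TBDPS-oxy)-4-methylhex-4-enoate
Product: 22 (3S,4E)-6-(TBS-oxy)-3-(TBDPS-oxy)-4-methylhex-4-en-1-ol, via aldehyde 21 (not isolated)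
Conditions: i-Bu2AlH (2.5 equiv), CH2Cl2, −78 to 0 °C; Rochelle salt work-up
Reagents that add atoms: none
Why: Hydride reduction of the ester is taken through aldehyde 21 to the alcohol because partial reduction of a tert-butyl ester does not stop cleanly, and the silyl ethers are inert.

Step 13
Reactants: 22 (3S,4E)-6-(TBS-oxy)-3-(TBDPS-oxy)-4-methylhex-4-en-1-ol
Product: 21 (3S,4E)-6-(TBS-oxy)-3-(TBDPS-oxy)-4-methylhex-4-enal
Conditions: Dess–Martin periodinane, pyridine, CH2Cl2, 0 °C to rt
Reagents that add atoms: none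
Why: Dess–Martin oxidation under buffered, non-basic conditions gives the β-silyloxy aldehyde without β-elimination, and the stereocentre is not α to the carbonyl.

Step 14
Reactants: 21 (3S,4E)-6-(TBS-oxy)-3-(TBDPS-oxy)-4-methylhex-4-enal; 23 isopropyltriphenylphosphonium iodide
Product: 25 (2E,4S)-1-(TBS-oxy)-4-(TBDPS-oxy)-3,7-dimethylocta-2,6-diene, via isopropylidene ylide 24 (not isolated)
Conditions: 23, n-BuLi, THF, 0 °C; then 21, −78 to 0 °C
Reagents that add atoms: none
Why: Wittig olefination with the non-stabilised isopropylidene ylide adds to the aldehyde at −78 °C faster than it enolises it, and the new alkene has two identical methyl groups so no geometry issue arises.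

Step 15
Reactants: 25 (2E,4S)-1-(TBS-oxy)-4-(TBDPS-oxy)-3,7-dimethylocta-2,6-diene
Product: 26 (2E,4S)-4-(TBDPS-oxy)-3,7-dimethylocta-2,6-dien-1-ol
Conditions: PPTS (cat.), MeOH/CH2Cl2, rt
Reagents that add atoms: none
Why: Acid-catalysed methanolysis removes the unhindered primary TBS ether far faster than the hindered secondary TBDPS ether.

Step 16
Reactants: 26 (2E,4S)-4-(TBDPS-oxy)-3,7-dimethylocta-2,6-dien-1-ol
Product: 28 (2E,4S)-1-chloro-4-(TBDPS-oxy)-3,7-dimethylocta-2,6-diene (fragment B), via allylic mesylate 27 (not isolated)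
Conditions: MsCl, Et3N, CH2Cl2, −30 °C; then LiCl, THF, 0 °C
Reagents that add atoms: lithium chloride, [Li+].[Cl-]; methanesulfonyl chloride, CS(=O)(=O)Cl (stays only in 27)
Why: Mesylation and SN2 displacement by chloride give the primary allylic chloride without transposition, since the alternative SN2' terminus is fully substituted, and the E geometry is kept.

Step 17
Reactants: 12 fragment A aryl iodide; 28 fragment B allylic chloride
Product: 31 methyl 3-[(2E)-4-(TBS-oxy)-3-methylbut-2-en-1-yl]-5-[(2E,4S)-4-(TBDPS-oxy)-3,7-dimethylocta-2,6-dien-1-yl]-4-methoxybenzoate, via arylmagnesium chloride 29 (not isolated), via arylzinc chloride 30 (not isolated)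
Conditions: 12, i-PrMgCl·LiCl, THF, −30 °C; ZnCl2, −30 to 0 °C; then 28, Pd(PPh3)4 (5 mol %), THF, 0 °C to rt
Reagents that add atoms: isopropylmagnesium chloride–lithium chloride, CC(C)[Mg]Cl.[Li+].[Cl-] (Mg and Cl stay only in 29); zinc chloride, Cl[Zn]Cl (Zn and Cl stay only in 30)
Why: Iodine–magnesium exchange (ester tolerated at −30 °C), transmetalation to zinc and a Negishi allyl–aryl coupling on zerovalent palladium form the bond at the unsubstituted allyl terminus with retention of E geometry, and the remote S stereocentre is not touched.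

Step 18
Reactants: 31 bis-silyl ether methyl ester
Product: 32 methyl 3-[(2E,4S)-4-hydroxy-3,7-dimethylocta-2,6-dien-1-yl]-5-[(2E)-4-hydroxy-3-methylbut-2-en-1-yl]-4-methoxybenzoate
Conditions: Bu4NF (4 equiv), THF, 0 °C to rt
Reagents that add atoms: none
Why: Fluoride-mediated desilylation removes both silyl ethers under non-acidic conditions that spare the ionisable allylic alcohols and the alkene geometries.

Step 19
Reactants: 32 diol methyl ester
Product: 33 3-[(2E,4S)-4-hydroxy-3,7-dimethylocta-2,6-dien-1-yl]-5-[(2E)-4-hydroxy-3-methylbut-2-en-1-yl]-4-methoxybenzoic acid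
Conditions: LiOH·H2O, THF/MeOH/H2O, rt; then 0.5 M HCl to pH 4 at 0 °C
Reagents that add atoms: lithium hydroxide, [Li+].[OH-]
Why: Saponification of the unhindered methyl benzoate followed by mild acidification releases the acid without ionising the allylic alcohols or touching the stereocentre.

**Compound list**

1 | methyl 4-hydroxy-3-iodobenzoate | COC(=O)c1ccc(O)c(I)c1 | starting material
2 | allyl bromide | C=CCBr | starting material
3 | methyl 3-iodo-4-(prop-2-en-1-yloxy)benzoate | COC(=O)c1ccc(OCC=C)c(I)c1 | intermediate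
4 | methyl 5-iodo-4-oxo-3-(prop-2-en-1-yl)cyclohexa-1,5-diene-1-carboxylate (racemic ortho-dienone) | COC(=O)C1=CC(CC=C)C(=O)C(I)=C1 | intermediate
5 | methyl 4-hydroxy-3-iodo-5-(prop-2-en-1-yl)benzoate | COC(=O)c1cc(I)c(O)c(CC=C)c1 | intermediate
6 | methyl 3-iodo-4-methoxy-5-(prop-2-en-1-yl)benzoate | COC(=O)c1cc(I)c(OC)c(CC=C)c1 | intermediate
7 | methyl 3-(2,3-dihydroxypropyl)-5-iodo-4-methoxybenzoate (racemic) | COC(=O)c1cc(I)c(OC)c(CC(O)CO)c1 | intermediate
8 | methyl 3-iodo-4-methoxy-5-(2-oxoethyl)benzoate | COC(=O)c1cc(I)c(OC)c(CC=O)c1 | intermediate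
9 | 2-(triphenylphosphoranylidene)propanal | CC(C=O)=P(c1ccccc1)(c1ccccc1)c1ccccc1 | starting material
10 | methyl 3-iodo-4-methoxy-5-[(2E)-3-methyl-4-oxobut-2-en-1-yl]benzoate | COC(=O)c1cc(I)c(OC)c(C/C=C(\C)C=O)c1 | intermediate
11 | methyl 3-[(2E)-4-hydroxy-3-methylbut-2-en-1-yl]-5-iodo-4-methoxybenzoate | COC(=O)c1cc(I)c(OC)c(C/C=C(\C)CO)c1 | intermediate
12 | methyl 3-[(2E)-4-(TBS-oxy)-3-methylbut-2-en-1-yl]-5-iodo-4-methoxybenzoate | COC(=O)c1cc(I)c(OC)c(C/C=C(\C)CO[Si](C)(C)C(C)(C)C)c1 | intermediate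
13 | (TBS-oxy)acetaldehyde | CC(C)(C)[Si](C)(C)OCC=O | starting material
14 | ethyl 2-(triphenylphosphoranylidene)propanoate | CCOC(=O)C(C)=P(c1ccccc1)(c1ccccc1)c1ccccc1 | starting material
15 | ethyl (2E)-4-(TBS-oxy)-2-methylbut-2-enoate | CCOC(=O)/C(C)=C/CO[Si](C)(C)C(C)(C)C | intermediate
16 | tert-butyl acetate | CC(=O)OC(C)(C)C | starting material
17 | lithium 1-tert-butoxyethenolate (lithium enolate of 16) | C=C(O[Li])OC(C)(C)C | intermediate
18 | tert-butyl (4E)-6-(TBS-oxy)-4-methyl-3-oxohex-4-enoate | CC(C)(C)[Si](C)(C)OC/C=C(\C)C(=O)CC(=O)OC(C)(C)C | intermediate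
19 | tert-butyl (3S,4E)-6-(TBS-oxy)-3-hydroxy-4-methylhex-4-enoate | CC(C)(C)[Si](C)(C)OC/C=C(\C)[C@@H](O)CC(=O)OC(C)(C)C | intermediate
20 | tert-butyl (3S,4E)-6-(TBS-oxy)-3-(TBDPS-oxy)-4-methylhex-4-enoate | CC(C)(C)[Si](C)(C)OC/C=C(\C)[C@@H](O[Si](c1ccccc1)(c1ccccc1)C(C)(C)C)CC(=O)OC(C)(C)C | intermediate
21 | (3S,4E)-6-(TBS-oxy)-3-(TBDPS-oxy)-4-methylhex-4-enal | CC(C)(C)[Si](C)(C)OC/C=C(\C)[C@@H](O[Si](c1ccccc1)(c1ccccc1)C(C)(C)C)CC=O | intermediate
22 | (3S,4E)-6-(TBS-oxy)-3-(TBDPS-oxy)-4-methylhex-4-en-1-ol | CC(C)(C)[Si](C)(C)OC/C=C(\C)[C@@H](O[Si](c1ccccc1)(c1ccccc1)C(C)(C)C)CCO | intermediate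
23 | isopropyltriphenylphosphonium iodide | CC(C)[P+](c1ccccc1)(c1ccccc1)c1ccccc1.[I-] | starting material
24 | isopropylidenetriphenylphosphorane | CC(C)=P(c1ccccc1)(c1ccccc1)c1ccccc1 | intermediate
25 | (2E,4S)-1-(TBS-oxy)-4-(TBDPS-oxy)-3,7-dimethylocta-2,6-diene | CC(C)(C)[Si](C)(C)OC/C=C(\C)[C@@H](O[Si](c1ccccc1)(c1ccccc1)C(C)(C)C)CC=C(C)C | intermediate
26 | (2E,4S)-4-(TBDPS-oxy)-3,7-dimethylocta-2,6-dien-1-ol | OC/C=C(\C)[C@@H](O[Si](c1ccccc1)(c1ccccc1)C(C)(C)C)CC=C(C)C | intermediate
27 | (2E,4S)-4-(TBDPS-oxy)-3,7-dimethylocta-2,6-dien-1-yl methanesulfonate | CS(=O)(=O)OC/C=C(\C)[C@@H](O[Si](c1ccccc1)(c1ccccc1)C(C)(C)C)CC=C(C)C | intermediate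
28 | (2E,4S)-1-chloro-4-(TBDPS-oxy)-3,7-dimethylocta-2,6-diene | ClC/C=C(\C)[C@@H](O[Si](c1ccccc1)(c1ccccc1)C(C)(C)C)CC=C(C)C | intermediate
29 | arylmagnesium chloride from 12 (chloromagnesio in place of iodo) | COC(=O)c1cc([Mg]Cl)c(OC)c(C/C=C(\C)CO[Si](C)(C)C(C)(C)C)c1 | intermediate
30 | arylzinc chloride from 29 (chlorozincio in place of chloromagnesio) | COC(=O)c1cc([Zn]Cl)c(OC)c(C/C=C(\C)CO[Si](C)(C)C(C)(C)C)c1 | intermediate
31 | methyl 3-[(2E)-4-(TBS-oxy)-3-methylbut-2-en-1-yl]-5-[(2E,4S)-4-(TBDPS-oxy)-3,7-dimethylocta-2,6-dien-1-yl]-4-methoxybenzoate | COC(=O)c1cc(C/C=C(\C)CO[Si](C)(C)C(C)(C)C)c(OC)c(C/C=C(\C)[C@@H](O[Si](c2ccccc2)(c2ccccc2)C(C)(C)C)CC=C(C)C)c1 | intermediate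
32 | methyl 3-[(2E,4S)-4-hydroxy-3,7-dimethylocta-2,6-dien-1-yl]-5-[(2E)-4-hydroxy-3-methylbut-2-en-1-yl]-4-methoxybenzoate | COC(=O)c1cc(C/C=C(\C)CO)c(OC)c(C/C=C(\C)[C@@H](O)CC=C(C)C)c1 | intermediate
33 | 3-[(2E,4S)-4-hydroxy-3,7-dimethylocta-2,6-dien-1-yl]-5-[(2E)-4-hydroxy-3-methylbut-2-en-1-yl]-4-methoxybenzoic acid | COc1c(C/C=C(\C)CO)cc(C(=O)O)cc1C/C=C(\C)[C@@H](O)CC=C(C)C | target

**Step count**

Total: 19 steps. Longest linear sequence: 12 steps (steps 8 to 16, then 17 to 19). The arene branch is 7 steps before the coupling.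

**Three steps most likely to fail**

Step 5 (Wittig of a labile arylacetaldehyde with a sluggish formyl ylide at 80 °C; aldol self-condensation of 8 could erode the yield). The fallback sets out from 6 and comes back to the route at 11, replacing steps 4 to 6. Cross-metathesis of 6 with 2-methylbut-2-ene (second-generation Grubbs catalyst, RuCl2(=CHPh)(H2IMes)(PCy3), CH2Cl2, 40 °C) gives the prenyl arene methyl 3-iodo-4-methoxy-5-(3-methylbut-2-en-1-yl)benzoate F1. Allylic oxidation with SeO2 (cat.) and t-BuOOH in CH2Cl2 then oxidises the E-methyl group selectively. The crude product is treated under the step 6 conditions, so that any enal 10 formed alongside is converged onto 11.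

Step 10 (no enzyme of the panel may accept the bulky, lipophilic β-keto ester with high S selectivity). The fallback sets out from 13 (with 9) and comes back to the route at 25, replacing steps 8 to 14; it sets the stereocentre by a C–C bond-forming asymmetric catalysis instead of a ketone reduction. Wittig reaction of 13 with 9 (toluene, 80 °C) gives (2E)-4-(TBS-oxy)-2-methylbut-2-enal F2. Catalytic asymmetric Keck allylation ((S)-BINOL and Ti(OiPr)4, 10 mol % each, allyltributylstannane, 4 Å molecular sieves, CH2Cl2, −20 °C) gives (4S,5E)-7-(TBS-oxy)-5-methylhepta-1,5-dien-4-ol F3. The sense of induction is predicted by analogy with benzaldehyde and would be checked by Mosher analysis. Silylation (TBDPSCl, imidazole, DMF) gives (4S,5E)-7-(TBS-oxy)-4-(TBDPS-oxy)-5-methylhepta-1,5-diene F4. Cross-metathesis of its terminal alkene with 2-methylbut-2-ene (second-generation Grubbs catalyst, RuCl2(=CHPh)(H2IMes)(PCy3), CH2Cl2, 40 °C) turns the allyl into the prenyl terminus and gives 25.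

Step 17 (incomplete exchange or transmetalation, or loss of regio- or E-selectivity in the allyl–aryl coupling). The fallback sets out from 12 and 26 and comes back to the route at 31, replacing steps 16 and 17; it changes both partners, from an arylzinc and a chloride to an arylboronate and a carbonate. Miyaura borylation of 12 (bis(pinacolato)diboron, PdCl2(dppf), KOAc, dioxane, 80 °C) gives methyl 3-[(2E)-4-(TBS-oxy)-3-methylbut-2-en-1-yl]-4-methoxy-5-(4,4,5,5-tetramethyl-1,3,2-dioxaborolan-2-yl)benzoate F5. Acylation of 26 (methyl chloroformate, pyridine, CH2Cl2, 0 °C) gives (2E,4S)-4-(TBDPS-oxy)-3,7-dimethylocta-2,6-dien-1-yl methyl carbonate F6. Suzuki–Miyaura-type allyl–aryl coupling of F5 with F6 (Pd(PPh3)4, THF, 60 °C; the methoxide released on ionisation activates the boronate) joins the aryl group to the unsubstituted allyl terminus and gives 31.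

**Further compounds**

F1 | step 5 | methyl 3-iodo-4-methoxy-5-(3-methylbut-2-en-1-yl)benzoate | COC(=O)c1cc(I)c(OC)c(CC=C(C)C)c1
F2 | step 10 | (2E)-4-(TBS-oxy)-2-methylbut-2-enal | CC(C)(C)[Si](C)(C)OC/C=C(\C)C=O
F3 | step 10 | (4S,5E)-7-(TBS-oxy)-5-methylhepta-1,5-dien-4-ol | CC(C)(C)[Si](C)(C)OC/C=C(\C)[C@@H](O)CC=C
F4 | step 10 | (4S,5E)-7-(TBS-oxy)-4-(TBDPS-oxy)-5-methylhepta-1,5-diene | CC(C)(C)[Si](C)(C)OC/C=C(\C)[C@@H](O[Si](c1ccccc1)(c1ccccc1)C(C)(C)C)CC=C
F5 | step 17 | methyl 3-[(2E)-4-(TBS-oxy)-3-methylbut-2-en-1-yl]-4-methoxy-5-(4,4,5,5-tetramethyl-1,3,2-dioxaborolan-2-yl)benzoate | COC(=O)c1cc(B2OC(C)(C)C(C)(C)O2)c(OC)c(C/C=C(\C)CO[Si](C)(C)C(C)(C)C)c1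
F6 | step 17 | (2E,4S)-4-(TBDPS-oxy)-3,7-dimethylocta-2,6-dien-1-yl methyl carbonate | COC(=O)OC/C=C(\C)[C@@H](O[Si](c1ccccc1)(c1ccccc1)C(C)(C)C)CC=C(C)C
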